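The vessel was closed and stirred, so Monday's heating at 2.5 min could act on the part of the charge that had not yet reached a product, and that part was what I set out to reckon.

in all of them: substrate 5.0 × 10⁻⁴ M
- dawn: first nucleophile 2 mM; solid second nucleophile 0.71 mM; temperature 55 °C; run made earlier
- summer: first nucleophile 2 mM; solid second nucleophile 3.5 mM; temperature 80 °C; run made earlier
- Wednesday's: first nucleophile 2.00 mM; solid second nucleophile 2.50 mM; at 60 °C throughout; time 5.0 min
- Monday's: first nucleophile 2.00 mM; solid second nucleophile 0.600 mM; at 60 °C until 2.5 min, from then on at 100 °C; time 5.0 min

- dawn (time / min: target / %): 0.167: 5.0; 0.500: 20.1; 0.833: 32.4; 1.33: 44.8; 2.00: 53.5; 2.50: 57.0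
- summer (time / s: target / %): 10.0: 52.0; 12.0: 59.9; 20.0: 76.1; 30.0: 80.9; 40.0: 82.7; 60.0: 82.1

(scatter of a reading: 0.3 percentage points)

- solid second nucleophile is a solid; its amount is given per volume of the solution
- steps that have been proposed: substrate -> intermediate; first nucleophile + intermediate -> target; second nucleophile + intermediate -> other capture product; intermediate -> solvolysis product; solid second nucleophile <-> second nucleophile
- at the start none of the solid second nucleophile is in solution

- which one finishes higher in amount of target, in percent of the substrate charged ("neither" within 2 percentage points) (Wednesday's / Monday's / neither)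
- amount of target at the end, in percent of the substrate charged, Wednesday's
- amount of target at the end, in percent of the substrate charged, Monday's

I built the flask up one process at a time. With the first step alone, substrate, the limiting reagent, simply decays. I read its rate constant as 1.09 min⁻¹ from the falling slope of target in the dawn run, and as 9.30 min⁻¹ from the approach to the plateau in the summer run. Interpolating the logarithm in temperature gave me 1.67 min⁻¹ at 60 °C, so 1.54 % of the substrate stood at the change.

Then I added the capture steps. The first dawn readings extrapolated to a lag of 0.0567 min, which I took as the lifetime of the intermediate, and putting the first answer back through that lifetime gave 0.146 % of intermediate. Their sum was the exposed share, the part of the substrate charged that has not yet passed through its split when the temperature changes 1.68 %, which I reckoned at 1.68 %.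

Last came the worth of that share. If the whole exposed part became target in Monday's and none of it did in Wednesday's, Monday's would lead by 1.7 percentage points, which is less than the margin. The solid charges also differ, and for them I had no reckoning. I committed to a tie on the ground of temperature.

The forecast said neither, with 66 % for Wednesday's and 68 % for Monday's, and of the solid it said “Extra solid should change little”.

The simulation gave neither, with 69.7 % for Wednesday's and 70.2 % for Monday's.

    substrate → intermediate (k = 0.0229 s⁻¹, Ea = 91.0 kJ mol⁻¹)
    first nucleophile + intermediate → target (k = 73.2 L mol⁻¹ s⁻¹, Ea = 35.0 kJ mol⁻¹)
    second nucleophile + intermediate → other capture product (k = 9260 L mol⁻¹ s⁻¹, Ea = 12.0 kJ mol⁻¹)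
    intermediate → solvolysis product (k = 0.00478 s⁻¹, Ea = 92.0 kJ mol⁻¹)
    solid second nucleophile ⇌ second nucleophile, rate k5*(cs5 - [second nucleophile]) while solid is left; crystals form when [second nucleophile] > cs5 (solubility = 0.0200 mM, k = 0.0876 s⁻¹)
    (constants at 60 °C)

Up to 2.50 min Wednesday's and Monday's ran alike, with target at 68.3 % and 68.3 % and second nucleophile at 1.67 × 10⁻⁵ M and 1.67 × 10⁻⁵ M, despite their different solid charges. The exposed share in each flask was then 3.51 % against my 1.68 %; after that point Wednesday's added 1.4 points of target and Monday's, in its hot remainder, added 1.9 points, which put Monday's 0.50 points ahead of Wednesday's. For a flask like Wednesday's kept at 35 °C, the first step of the same reckoning gave 37.6 % of substrate unspent at the end, and that flask held 62.0 % of substrate with 13.0 % of target.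

The earlier runs and the new flask are simulated for substances that don't exist, and the scatter is random.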